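## Analysis of the target

Degalloyl theasinensin F (29) is an unsymmetrical dimer of two flavan-3-ols. One half is a 5,7-dihydroxychroman (rings A and C) carrying the catechol ring B at C2; the other is a second 5,7-dihydroxychroman carrying the pyrogallol ring B' at C2'. The halves are joined only by the aryl–aryl bond between ring B and ring B'.

Each heterocycle has two adjacent stereocentres (C2/C3 and C2'/C3'), all four R. Aryl and hydroxyl are therefore cis on each ring C, and both halves have the same handedness. The two pairs are too far apart for one to control the other.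

The biaryl bond carries three ortho substituents (C2, C2' and one hydroxyl of ring B') and is hindered. Its sense of twist is not part of the structure as drawn.

The nine phenols make the molecule air-sensitive. The phloroglucinol rings A are strongly nucleophilic and meet any electrophile or oxidant before rings B and B' do. The benzylic C2–O1 bonds open under acid with loss of the cis relationship, so the end game must be neutral and reductive.

Two problems dominate. The first is the hindered bond between two different electron-rich rings, which a cross-coupling would have to force. The second is the cis geometry of both rings C, the less stable arrangement.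

The route rests on ring B. Its atoms are a1 (bonded to C2), a2 (bonded to ring B'), a3 (H), a4 and a5 (both oxygenated) and a6 (H). The a1–a2 edge can be an alkyne that joins chroman carbon C2 to ring B', and a3–a6 is then a 2,3-dioxygenated butadiene.

## Retrosynthetic reasoning

**29 to 27.** The nine O–benzyl bonds of 28 and, before that, the two O–silyl bonds of 27 are cut. Benzyl ethers are chosen because they survive organometallic, basic and mildly oxidising steps and leave by neutral hydrogenolysis. The two silyl ethers on ring B come with the diene.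

**27 to 23 and 25.** Ring B is cut at a2–a3 and a6–a1. This leaves alkyne 23, in which a1 and a2 are the two sp carbons, and the symmetric diene 25, which supplies a3 to a6 with both oxygens in place. The cut is made here because it removes the hindered biaryl bond from the list of bonds that must be formed by coupling. The axis appears when the ring is built. The forward reaction must add the diene across a crowded internal alkyne (giving 26) and then remove two hydrogens without touching the four stereocentres.

**25 to 24.** The two O–Si bonds are cut, which leads to diketone 24. Double enol silylation is all that is required.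

**23 to 15 and 22.** The bond between the alkyne and ring B' is cut, giving terminal alkyne 15 and aryl bromide 22. Both halves are then complete, stereodefined chromans that meet in one coupling.

**15 to 14, and 22 to 21.** In each chroman the aryl–oxygen bond O1–C8a is cut, with fluoride as the leaving group on ring A. This bond is chosen, and not C2–O1, because the carbinol carbon then keeps its configuration. A syn alcohol gives the cis ring directly and no later inversion at C3 is needed. The fluorine is meta to both benzyloxy groups, so it is not deactivated by resonance.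

**14 and 21 to 9.** The C2–C(alkyne) bond of 14 and the C2'–C(aryl) bond of 21 are cut. Both lead back to one α-benzyloxy aldehyde, 9. Its partners are the alkynyl unit from 10 (through 11, 12 and 13) and the aryl unit from 19 (through 20). One aldehyde thus serves both halves, and the chelating α-benzyloxy group should direct each nucleophile to the syn product that the retentive ring closure needs.

**9 to 1 and 4.** Aldehyde 9 is taken back through alcohol 8 and ethers 7 and 6. Cutting C4–C4a then gives aryllithium 5 and the commercial epoxide 4, whose stereocentre becomes C3 of both halves. Compound 5 comes from bromide 3, made from fluoroarene 2 and ultimately from 1. The bromine fixes the position of the metal without any question of regiochemistry at the organometallic stage.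

**19 to 16.** The C–Br bond of 19 is cut to give the symmetric iodide 18, in which both open positions are equivalent. Compound 18 comes from triol 17 and the commercial trimethyl ether 16. Iodine and bromine are placed so that the iodine becomes the metal and the bromine stays as the coupling handle next to C2'.

## Alternatives that were turned down

**Alternative 1:** Both rings A are cut at C4a–C5, which turns each into an open polyketide chain masked as a dioxinone. The precursor is the biaryl bis(diketo-dioxinone) A1.

- Forward key step: thermolysis of A1 in an alcohol would open both dioxinones to β-keto esters. A magnesium alkoxide would then steer each chain into a Claisen condensation, C4a onto the ester carbon, to give the bis(trihydroxychalcone) A2.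
- For it: it follows the biosynthesis and builds the most electron-rich rings last, so they never face electrophilic steps. It forms two rings and two C–C bonds in one flask, twice what the chosen key step does. On that point it is stronger.
- Against it: A2 contains none of the four stereocentres and neither ring C. Each chalcone would still need ring closure, C3 oxygenation, C4 deoxygenation and a trans-to-cis correction, twice, on a substrate with six free phenols. The enones of A1 are Michael acceptors under alkoxide, and the aldol mode of cyclisation competes with the Claisen mode. A1 also already contains the tri-ortho-substituted biaryl, so the hardest bond must first be made by a hindered coupling of two electron-rich rings.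
- Comparison: the chosen strategy has both heterocycles complete and stereodefined before its key step and never couples the biaryl.

**Alternative 2:** Both rings C are cut at O1–C2 and C3–C4. Each ring is then the [4+2] adduct of an ortho-quinone methide and an alkene. The precursors are the biaryl bis[(Z)-alkenylboronate] A3 and the hydroxybenzyl alcohol A4.

- Forward key step: a chiral phosphoric acid would dehydrate A4 to the quinone methide and guide its addition to each Z-alkene of A3. The product is the bis(cis-3-borylflavan) A5, whose C–B bonds would be oxidised with retention.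
- For it: four bonds, two rings and all four stereocentres arise in one operation, and the cis geometry follows from the alkene geometry. In convergence and in stereocentres set per step it clearly surpasses the chosen route, whose key step sets none.
- Against it: an alkenylboronate is a weakly nucleophilic 2π partner, and a quinone methide stabilised by two benzyloxy groups is a poor electrophile. Catalyst control must hold twice on one molecule, next to a hindered axis, and each lapse multiplies into diastereomers that are hard to separate at this size. A3 again needs the hindered biaryl coupling first.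
- Comparison: the chosen route sets its stereochemistry by substrate-controlled additions to one small aldehyde and keeps its single uncertain step free of stereochemical demands.

**Alternative 3:** Both rings C are cut at O1–C8a. The precursor is the biaryl bis(bromo diol) monosilyl ether A6, whose syn oxygen pattern would come from asymmetric dihydroxylation of two E-alkenes.

- Forward key step: a palladium catalyst with a bulky dialkylbiarylphosphine and a carbonate base would couple each benzylic hydroxyl with the ortho-bromide of ring A to give A7. C2–O is not broken, so the syn precursor gives the cis ring.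
- For it: this is the same retentive logic that the chosen route uses for its own ring closures. Reagent-controlled dihydroxylation treats both halves alike, and two rings close in one step. On stereochemical generality it is at least as strong.
- Against it: palladium alkoxides of secondary benzylic alcohols tend to lose a β-hydride, giving ketone and debrominated arene, and this must be avoided twice on a crowded substrate. The ring-A bromides exclude any other halogen handle. The biaryl must again exist before the key step.
- Comparison: the chosen route gets the same retention by metal-free displacement of fluoride, where β-hydride loss cannot occur, and needs no biaryl coupling.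

Key step: step 16

Assumption: the structure defines the four carbon stereocentres but not the twist about the ring B–ring B' bond, so the route does not control that axis; rotamers that interconvert slowly would be separated or equilibrated at the stage of 28 or 29.

## Route

Step 1
Reactants: 1 1,3,5-trifluorobenzene
Product: 2 1,3-bis(benzyloxy)-5-fluorobenzene
Conditions: BnOH (2.1 equiv), NaH, NMP, 0 → 80 °C
Reagents that add atoms: benzyl alcohol, OCc1ccccc1
Why: Twofold nucleophilic aromatic substitution; each fluorine of 1 is activated by the two meta fluorines, and every benzyloxy group introduced slows the next exchange, so two equivalents of alkoxide should stop at 2.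

Step 2
Reactants: 2 1,3-bis(benzyloxy)-5-fluorobenzene
Product: 3 1,5-bis(benzyloxy)-2-bromo-3-fluorobenzene
Conditions: NBS (1.0 equiv), MeCN, 0 °C → rt
Reagents that add atoms: N-bromosuccinimide, O=C1CCC(=O)N1Br
Why: Electrophilic aromatic bromination; attack para to one benzyloxy group and next to the small fluorine should be preferred over the position squeezed between the two benzyloxy groups, and one equivalent at low temperature limits dibromination.

Step 3
Reactants: 3 1,5-bis(benzyloxy)-2-bromo-3-fluorobenzene; 4 (R)-trityl glycidyl ether [(2R)-2-[(trityloxy)methyl]oxirane]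
Product: 6 (2R)-1-[2,4-bis(benzyloxy)-6-fluorophenyl]-3-(trityloxy)propan-2-ol, via aryllithium 5 (not isolated)
Conditions: n-BuLi, THF, −78 °C; then 4, BF3·OEt2, −78 °C
Reagents that add atoms: none
Why: Bromine–lithium exchange fixes the position of the metal, and 5 should not lose LiF at −78 °C; Lewis-acid-assisted opening of the terminal epoxide at its CH2 carbon forms C4–C4a without touching the stereocentre of 4, which becomes C3 of both halves.

Step 4
Reactants: 6 (2R)-1-[2,4-bis(benzyloxy)-6-fluorophenyl]-3-(trityloxy)propan-2-ol
Product: 7 1,5-bis(benzyloxy)-2-[(2R)-2-(benzyloxy)-3-(trityloxy)propyl]-3-fluorobenzene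
Conditions: NaH, BnBr, Bu4NI (cat.), THF/DMF, 0 °C → rt
Reagents that add atoms: benzyl bromide, BrCc1ccccc1
Why: Williamson etherification; alkylation of the alkoxide at 0 °C is much faster than a five-membered displacement of the ortho fluorine, and a trityl ether cannot migrate to the neighbouring oxygen as a silyl ether could.

Step 5
Reactants: 7 1,5-bis(benzyloxy)-2-[(2R)-2-(benzyloxy)-3-(trityloxy)propyl]-3-fluorobenzene
Product: 8 (2R)-2-(benzyloxy)-3-[2,4-bis(benzyloxy)-6-fluorophenyl]propan-1-ol
Conditions: TsOH·H2O (cat.), MeOH/CH2Cl2, rt
Reagents that add atoms: none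
Why: Acid-catalysed solvolysis of the trityl ether through the trityl cation, which methanol captures; benzyl ethers and the aryl fluoride are inert to catalytic sulfonic acid at room temperature.

Step 6
Reactants: 8 (2R)-2-(benzyloxy)-3-[2,4-bis(benzyloxy)-6-fluorophenyl]propan-1-ol
Product: 9 (2R)-2-(benzyloxy)-3-[2,4-bis(benzyloxy)-6-fluorophenyl]propanal
Conditions: Dess–Martin periodinane, NaHCO3, CH2Cl2, 0 °C → rt
Reagents that add atoms: none
Why: Dess–Martin oxidation under buffered, non-basic conditions should give the α-benzyloxy aldehyde without epimerisation; 9 is used at once in steps 7 and 12.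

Step 7
Reactants: 9 (2R)-2-(benzyloxy)-3-[2,4-bis(benzyloxy)-6-fluorophenyl]propanal; 10 trimethylsilylacetylene
Product: 14 (2R,3R)-2-(benzyloxy)-1-[2,4-bis(benzyloxy)-6-fluorophenyl]pent-4-yn-3-ol, via lithium (trimethylsilyl)acetylide 11 (not isolated), via (trimethylsilyl)ethynylzinc bromide 12 (not isolated), via silylated alkynol 13 (not isolated)
Conditions: 10, n-BuLi, Et2O, −78 °C; ZnBr2, 0 °C; then 9, −78 → 0 °C; then K2CO3, MeOH, rt
Reagents that add atoms: none
Why: Chelation-controlled (Cram-chelate) 1,2-addition: zinc bridges the carbonyl and the α-benzyloxy oxygen and the alkynyl group attacks the face away from the arylmethyl group, which sets the new carbinol as R, syn to the C–OBn centre; carbonate in methanol then removes the C-silyl group.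

Step 8
Reactants: 14 (2R,3R)-2-(benzyloxy)-1-[2,4-bis(benzyloxy)-6-fluorophenyl]pent-4-yn-3-ol
Product: 15 (2R,3R)-3,5,7-tris(benzyloxy)-2-ethynylchroman
Conditions: KHMDS (2.5 equiv), 18-crown-6, THF, 0 → 65 °C
Reagents that add atoms: none
Why: Intramolecular nucleophilic aromatic substitution (six-membered ring, O1–C8a); the fluorine is meta to both benzyloxy groups and so not deactivated by resonance, the carbinol C–O bond is not broken so the syn alcohol gives the cis chroman with retention, and the second equivalent of base holds the alkyne as its acetylide, which guards the propargylic C2–H.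

Step 9
Reactants: 16 5-iodo-1,2,3-trimethoxybenzene
Product: 17 5-iodobenzene-1,2,3-triol
Conditions: BBr3, CH2Cl2, −78 °C → rt; then H2O
Reagents that add atoms: none
Why: Lewis-acid cleavage of aryl methyl ethers by BBr3; the aryl iodide is untouched.

Step 10
Reactants: 17 5-iodobenzene-1,2,3-triol
Product: 18 1,2,3-tris(benzyloxy)-5-iodobenzene
Conditions: BnBr, K2CO3, DMF, 50 °C, under argon
Reagents that add atoms: benzyl bromide, BrCc1ccccc1
Why: Williamson etherification of the three phenols; exclusion of air protects the pyrogallol until it is alkylated.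

Step 11
Reactants: 18 1,2,3-tris(benzyloxy)-5-iodobenzene
Product: 19 1,2,3-tris(benzyloxy)-4-bromo-5-iodobenzene
Conditions: NBS (1.0 equiv), MeCN, 0 °C → rt
Reagents that add atoms: N-bromosuccinimide, O=C1CCC(=O)N1Br
Why: Electrophilic aromatic bromination; the two open positions of 18 are equivalent and each is ortho to one benzyloxy group and para to another, so only one monobromide can form, with bromine next to iodine.

Step 12
Reactants: 19 1,2,3-tris(benzyloxy)-4-bromo-5-iodobenzene; 9 (2R)-2-(benzyloxy)-3-[2,4-bis(benzyloxy)-6-fluorophenyl]propanal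
Product: 21 (1R,2R)-2-(benzyloxy)-3-[2,4-bis(benzyloxy)-6-fluorophenyl]-1-[3,4,5-tris(benzyloxy)-2-bromophenyl]propan-1-ol, via arylmagnesium chloride 20 (not isolated)
Conditions: i-PrMgCl·LiCl, THF, −40 °C; then 9, MgBr2·OEt2, CH2Cl2, −78 → −40 °C
Reagents that add atoms: none
Why: Iodine–magnesium exchange is selective for iodine over bromine, and the ortho-bromoaryl Grignard reagent should be stable below −20 °C; chelation-controlled addition to the magnesium-bridged α-benzyloxy aldehyde sets C1 (the later C2') as R, syn to the C–OBn centre.

Step 13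
Reactants: 21 (1R,2R)-2-(benzyloxy)-3-[2,4-bis(benzyloxy)-6-fluorophenyl]-1-[3,4,5-tris(benzyloxy)-2-bromophenyl]propan-1-ol
Product: 22 (2R,3R)-3,5,7-tris(benzyloxy)-2-[3,4,5-tris(benzyloxy)-2-bromophenyl]chroman
Conditions: KHMDS (1.3 equiv), 18-crown-6, THF, 0 → 65 °C
Reagents that add atoms: none
Why: Intramolecular nucleophilic aromatic substitution as in step 8, closing ring C' with retention at the carbinol carbon, so the syn alcohol gives the cis flavan; the bromide has no ortho hydrogen, so base cannot turn it into an aryne.

Step 14
Reactants: 15 (2R,3R)-3,5,7-tris(benzyloxy)-2-ethynylchroman; 22 (2R,3R)-3,5,7-tris(benzyloxy)-2-[3,4,5-tris(benzyloxy)-2-bromophenyl]chroman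
Product: 23 (2R,3R)-3,5,7-tris(benzyloxy)-2-({2,3,4-tris(benzyloxy)-6-[(2R,3R)-3,5,7-tris(benzyloxy)chroman-2-yl]phenyl}ethynyl)chroman
Conditions: PdCl2(PhCN)2 (5 mol%), t-Bu3P·HBF4 (10 mol%), CuI (5 mol%), i-Pr2NH, 1,4-dioxane, rt → 60 °C, degassed
Reagents that add atoms: none
Why: Sonogashira coupling; the bulky electron-rich trialkylphosphine is needed for oxidative addition of zerovalent palladium to the electron-rich, doubly ortho-substituted bromide, and the linear alkyne adds little strain at the crowded carbon.

Step 15
Reactants: 24 butane-2,3-dione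
Product: 25 2,3-bis(trimethylsilyloxy)buta-1,3-diene
Conditions: Me3SiOTf (2.2 equiv), Et3N, Et2O, 0 °C → rt
Reagents that add atoms: trimethylsilyl trifluoromethanesulfonate, C[Si](C)(C)OS(=O)(=O)C(F)(F)F
Why: Double soft enolisation and O-silylation of the 1,2-diketone; the diene is distilled and stored cold.

Step 16
Reactants: 23 the alkyne of step 14; 25 2,3-bis(trimethylsilyloxy)buta-1,3-diene
Product: 27 nonabenzyl bis(trimethylsilyl) degalloyl theasinensin F (ring B as catechol bis(trimethylsilyl) ether and all nine other hydroxyls as benzyl ethers), via 1,4-cyclohexadiene cycloadduct 26 (not isolated)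
Conditions: 25 (4 equiv), CoBr2(dppe) (20 mol%), Zn (40 mol%), ZnI2 (40 mol%), CH2Cl2, rt → 40 °C; then DDQ (1.1 equiv), 0 °C
Reagents that add atoms: none
Why: Zinc reduces CoBr2(dppe) to a monovalent cobalt species from which ZnI2 removes halide, so that the s-cis diene 25 and the alkyne of 23 can bind side by side. Oxidative cyclisation joins a diene terminus to an alkyne carbon in a cobaltacycle and reductive elimination forms the second bond, so a2–a3 and a6–a1 are made and ring B is closed as a six-membered carbocycle by intermolecular [4+2] annulation, giving the 1,4-cyclohexadiene 26. DDQ then takes a hydride from one doubly allylic methylene (a3 or a6), and the cation, stabilised by the adjacent silyloxy group, loses a proton from the other methylene to give the aromatic ring of 27; only two hydrogens leave. The closest known reaction type is the cobalt-catalysed neutral Diels–Alder reaction of unactivated internal alkynes with 2-silyloxy-1,3-dienes followed by DDQ dehydrogenation. No stereocentre is formed: C2, C3, C2' and C3' are spectators under these neutral conditions, and the twist of the new biaryl bond is not controlled. The symmetry of 25 removes any regiochemical question, so the step needs only chemoselectivity: the alkyne is the sole two-carbon π-system able to share the metal with the diene, and the benzyl ethers and arenes do not bind. In the oxidation the bis(silyloxy)cyclohexadiene is a far better hydride donor than the C4 methylenes of the two chromans, so about one equivalent of DDQ at 0 °C should stop at 27.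

Step 17
Reactants: 27 nonabenzyl bis(trimethylsilyl) degalloyl theasinensin F
Product: 28 nonabenzyl degalloyl theasinensin F (ring B as free catechol)
Conditions: Bu4NF, AcOH, THF, 0 °C, under argon
Reagents that add atoms: none
Why: Fluoride cleavage of the two aryl silyl ethers; acetic acid keeps the catechol protonated and so less prone to air oxidation, and benzyl ethers are unaffected.

Step 18
Reactants: 28 nonabenzyl degalloyl theasinensin F
Product: 29 degalloyl theasinensin F
Conditions: H2 (1 atm), Pd(OH)2/C, THF/MeOH, rt; filtration and concentration under argon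
Reagents that add atoms: none
Why: Hydrogenolysis of the nine benzyl ethers under neutral conditions; the ring C–O1 bonds are aryl alkyl ethers inside a ring and should survive, as is usual for benzylated flavan-3-ols, and no acid or base is present that could epimerise C2 or C2'.

## Compound list

1 | 1,3,5-trifluorobenzene | Fc1cc(F)cc(F)c1 | starting material
2 | 1,3-bis(benzyloxy)-5-fluorobenzene | Fc1cc(OCc2ccccc2)cc(OCc2ccccc2)c1 | intermediate
3 | 1,5-bis(benzyloxy)-2-bromo-3-fluorobenzene | Brc1c(F)cc(OCc2ccccc2)cc1OCc1ccccc1 | intermediate
4 | (R)-trityl glycidyl ether, (2R)-2-[(trityloxy)methyl]oxirane | C1O[C@H]1COC(c1ccccc1)(c1ccccc1)c1ccccc1 | starting material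
5 | [2,4-bis(benzyloxy)-6-fluorophenyl]lithium (not isolated) | [Li]c1c(F)cc(OCc2ccccc2)cc1OCc1ccccc1 | intermediate
6 | (2R)-1-[2,4-bis(benzyloxy)-6-fluorophenyl]-3-(trityloxy)propan-2-ol | O[C@H](Cc1c(F)cc(OCc2ccccc2)cc1OCc1ccccc1)COC(c1ccccc1)(c1ccccc1)c1ccccc1 | intermediate
7 | 1,5-bis(benzyloxy)-2-[(2R)-2-(benzyloxy)-3-(trityloxy)propyl]-3-fluorobenzene | C(c1ccccc1)O[C@H](Cc1c(F)cc(OCc2ccccc2)cc1OCc1ccccc1)COC(c1ccccc1)(c1ccccc1)c1ccccc1 | intermediate
8 | (2R)-2-(benzyloxy)-3-[2,4-bis(benzyloxy)-6-fluorophenyl]propan-1-ol | C(c1ccccc1)O[C@H](Cc1c(F)cc(OCc2ccccc2)cc1OCc1ccccc1)CO | intermediate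
9 | (2R)-2-(benzyloxy)-3-[2,4-bis(benzyloxy)-6-fluorophenyl]propanal | C(c1ccccc1)O[C@H](Cc1c(F)cc(OCc2ccccc2)cc1OCc1ccccc1)C=O | intermediate
10 | trimethylsilylacetylene | C#C[Si](C)(C)C | starting material
11 | lithium (trimethylsilyl)acetylide (not isolated) | [Li]C#C[Si](C)(C)C | intermediate
12 | (trimethylsilyl)ethynylzinc bromide (not isolated) | Br[Zn]C#C[Si](C)(C)C | intermediate
13 | (2R,3R)-2-(benzyloxy)-1-[2,4-bis(benzyloxy)-6-fluorophenyl]-5-(trimethylsilyl)pent-4-yn-3-ol (not isolated) | O[C@H](C#C[Si](C)(C)C)[C@H](OCc1ccccc1)Cc1c(F)cc(OCc2ccccc2)cc1OCc1ccccc1 | intermediate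
14 | (2R,3R)-2-(benzyloxy)-1-[2,4-bis(benzyloxy)-6-fluorophenyl]pent-4-yn-3-ol | O[C@H](C#C)[C@H](OCc1ccccc1)Cc1c(F)cc(OCc2ccccc2)cc1OCc1ccccc1 | intermediate
15 | (2R,3R)-3,5,7-tris(benzyloxy)-2-ethynylchroman | C(c1ccccc1)Oc1cc(OCc2ccccc2)c2c(c1)O[C@H](C#C)[C@H](OCc1ccccc1)C2 | intermediate
16 | 5-iodo-1,2,3-trimethoxybenzene | COc1cc(I)cc(OC)c1OC | starting material
17 | 5-iodobenzene-1,2,3-triol | Oc1cc(I)cc(O)c1O | intermediate
18 | 1,2,3-tris(benzyloxy)-5-iodobenzene | Ic1cc(OCc2ccccc2)c(OCc2ccccc2)c(OCc2ccccc2)c1 | intermediate
19 | 1,2,3-tris(benzyloxy)-4-bromo-5-iodobenzene | Brc1c(I)cc(OCc2ccccc2)c(OCc2ccccc2)c1OCc1ccccc1 | intermediate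
20 | [3,4,5-tris(benzyloxy)-2-bromophenyl]magnesium chloride (not isolated) | Cl[Mg]c1cc(OCc2ccccc2)c(OCc2ccccc2)c(OCc2ccccc2)c1Br | intermediate
21 | (1R,2R)-2-(benzyloxy)-3-[2,4-bis(benzyloxy)-6-fluorophenyl]-1-[3,4,5-tris(benzyloxy)-2-bromophenyl]propan-1-ol | Brc1c([C@@H](O)[C@H](OCc2ccccc2)Cc2c(F)cc(OCc3ccccc3)cc2OCc2ccccc2)cc(OCc2ccccc2)c(OCc2ccccc2)c1OCc1ccccc1 | intermediate
22 | (2R,3R)-3,5,7-tris(benzyloxy)-2-[3,4,5-tris(benzyloxy)-2-bromophenyl]chroman | Brc1c([C@H]2Oc3cc(OCc4ccccc4)cc(OCc4ccccc4)c3C[C@H]2OCc2ccccc2)cc(OCc2ccccc2)c(OCc2ccccc2)c1OCc1ccccc1 | intermediate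
23 | (2R,3R)-3,5,7-tris(benzyloxy)-2-({2,3,4-tris(benzyloxy)-6-[(2R,3R)-3,5,7-tris(benzyloxy)chroman-2-yl]phenyl}ethynyl)chroman | C(c1ccccc1)Oc1cc(OCc2ccccc2)c2c(c1)O[C@H](C#Cc1c([C@H]3Oc4cc(OCc5ccccc5)cc(OCc5ccccc5)c4C[C@H]3OCc3ccccc3)cc(OCc3ccccc3)c(OCc3ccccc3)c1OCc1ccccc1)[C@H](OCc1ccccc1)C2 | intermediate
24 | butane-2,3-dione | CC(=O)C(C)=O | starting material
25 | 2,3-bis(trimethylsilyloxy)buta-1,3-diene | C=C(O[Si](C)(C)C)C(=C)O[Si](C)(C)C | intermediate
26 | 1,4-cyclohexadiene cycloadduct: 4,5-bis(trimethylsilyloxy)cyclohexa-1,4-diene with the (2R,3R)-tris(benzyloxy)chroman-2-yl group on C1 and the ring B' aryl group on C2 (not isolated) | C(c1ccccc1)Oc1cc(OCc2ccccc2)c2c(c1)O[C@H](C1=C(c3c([C@H]4Oc5cc(OCc6ccccc6)cc(OCc6ccccc6)c5C[C@H]4OCc4ccccc4)cc(OCc4ccccc4)c(OCc4ccccc4)c3OCc3ccccc3)CC(O[Si](C)(C)C)=C(O[Si](C)(C)C)C1)[C@H](OCc1ccccc1)C2 | intermediate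
27 | nonabenzyl bis(trimethylsilyl) degalloyl theasinensin F | C(c1ccccc1)Oc1cc(OCc2ccccc2)c2c(c1)O[C@H](c1cc(O[Si](C)(C)C)c(O[Si](C)(C)C)cc1-c1c([C@H]3Oc4cc(OCc5ccccc5)cc(OCc5ccccc5)c4C[C@H]3OCc3ccccc3)cc(OCc3ccccc3)c(OCc3ccccc3)c1OCc1ccccc1)[C@H](OCc1ccccc1)C2 | intermediate
28 | nonabenzyl degalloyl theasinensin F (free catechol on ring B) | C(c1ccccc1)Oc1cc(OCc2ccccc2)c2c(c1)O[C@H](c1cc(O)c(O)cc1-c1c([C@H]3Oc4cc(OCc5ccccc5)cc(OCc5ccccc5)c4C[C@H]3OCc3ccccc3)cc(OCc3ccccc3)c(OCc3ccccc3)c1OCc1ccccc1)[C@H](OCc1ccccc1)C2 | intermediate
29 | degalloyl theasinensin F | Oc1cc(O)c2c(c1)O[C@H](c1cc(O)c(O)cc1-c1c([C@H]3Oc4cc(O)cc(O)c4C[C@H]3O)cc(O)c(O)c1O)[C@H](O)C2 | target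

## Step count and least certain steps

Total: 18 steps. Longest linear sequence: 12 steps (steps 1 to 6, then 12, 13, 14, 16, 17 and 18).

**Step 16 (key step).** The most likely failure is that no cycloaddition takes place. The alkyne lies between a doubly ortho-substituted aryl ring and a branched chromanyl carbon and may not enter the cobalt coordination sphere together with the diene. The diene would then be lost to dimerisation or to desilylation by ZnI2. A second hazard is over-oxidation by DDQ at the C4 methylenes of the chromans if the oxidant is used in excess or warm.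

The fallback moves the ring construction to a less crowded alkyne and sets out from 15. Deprotonation of 15 with n-BuLi and quenching with 2-isopropoxy-4,4,5,5-tetramethyl-1,3,2-dioxaborolane should give the alkynylboronate F1. Cobalt-catalysed cycloaddition of alkynylboronic esters with 25 and DDQ dehydrogenation is a known reaction type and should give the arylboronate F2. Suzuki–Miyaura coupling of F2 with bromide 22 (Pd(OAc)2, SPhos, K3PO4, toluene/water, 90 °C) would then form the biaryl bond. The silyl ethers are expected to be lost under the aqueous base, so the route is rejoined at 28.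

**Step 12.** Two processes can go wrong. The ortho-bromoaryl Grignard reagent can eliminate magnesium halide to an aryne if the temperature rises. Chelation control can also be weakened by the THF and LiCl that the exchange brings in, which would mean poor facial selectivity at C1.

The fallback sets out from 21 obtained as a mixture of C1 epimers. Oxidation with Dess–Martin periodinane gives the aryl ketone F3. Corey–Bakshi–Shibata reduction with BH3·SMe2 follows; with the aryl group as the larger substituent the (R)-2-methyl-oxazaborolidine should deliver the (1R) carbinol. This non-basic reduction should not epimerise the α-centre, and it returns to 21 as one diastereomer.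

**Step 7.** The likely failure is again poor facial selectivity, if part of the addition runs through an open, non-chelated transition state. Partial epimerisation of 9 before addition is also possible.

The fallback interrupts step 7 before the carbonate treatment and sets out from 13 as the epimer mixture. Dess–Martin oxidation gives the ynone F4. Asymmetric transfer hydrogenation with Ru[(S,S)-TsDPEN](p-cymene) in i-PrOH is reagent-controlled for alkynyl ketones and is expected to give the (3R) carbinol. It returns to 13, which is then desilylated to 14 as planned.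

**Step 14.** Oxidative addition to the electron-rich bromide flanked by a benzyloxy group and the chromanyl carbon may be slow. Copper-mediated oxidative dimerisation of 15 would then consume the alkyne.

The fallback changes the electrophile and sets out from 22. Bromine–lithium exchange with t-BuLi at −78 °C and an iodine quench should give the aryl iodide F5. F5 should couple with 15 under ordinary Sonogashira conditions (Pd(PPh3)2Cl2, CuI, Et3N, THF, rt) and return to 23.

## Further compounds

F1 | step 16 | (2R,3R)-3,5,7-tris(benzyloxy)-2-[(4,4,5,5-tetramethyl-1,3,2-dioxaborolan-2-yl)ethynyl]chroman | C(c1ccccc1)Oc1cc(OCc2ccccc2)c2c(c1)O[C@H](C#CB1OC(C)(C)C(C)(C)O1)[C@H](OCc1ccccc1)C2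
F2 | step 16 | (2R,3R)-3,5,7-tris(benzyloxy)-2-[2-(4,4,5,5-tetramethyl-1,3,2-dioxaborolan-2-yl)-4,5-bis(trimethylsilyloxy)phenyl]chroman | C(c1ccccc1)Oc1cc(OCc2ccccc2)c2c(c1)O[C@H](c1cc(O[Si](C)(C)C)c(O[Si](C)(C)C)cc1B1OC(C)(C)C(C)(C)O1)[C@H](OCc1ccccc1)C2
F3 | step 12 | (2R)-2-(benzyloxy)-3-[2,4-bis(benzyloxy)-6-fluorophenyl]-1-[3,4,5-tris(benzyloxy)-2-bromophenyl]propan-1-one | Brc1c(C(=O)[C@H](OCc2ccccc2)Cc2c(F)cc(OCc3ccccc3)cc2OCc2ccccc2)cc(OCc2ccccc2)c(OCc2ccccc2)c1OCc1ccccc1
F4 | step 7 | (2R)-2-(benzyloxy)-1-[2,4-bis(benzyloxy)-6-fluorophenyl]-5-(trimethylsilyl)pent-4-yn-3-one | O=C(C#C[Si](C)(C)C)[C@H](OCc1ccccc1)Cc1c(F)cc(OCc2ccccc2)cc1OCc1ccccc1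
F5 | step 14 | (2R,3R)-3,5,7-tris(benzyloxy)-2-[3,4,5-tris(benzyloxy)-2-iodophenyl]chroman | Ic1c([C@H]2Oc3cc(OCc4ccccc4)cc(OCc4ccccc4)c3C[C@H]2OCc2ccccc2)cc(OCc2ccccc2)c(OCc2ccccc2)c1OCc1ccccc1
A1 | alternative 1 | biaryl bis(diketo-dioxinone) pentabenzyl ether | O=C(/C=C/c1cc(OCc2ccccc2)c(OCc2ccccc2)cc1-c1c(/C=C/C(=O)CC(=O)CC2=CC(=O)OC(C)(C)O2)cc(OCc2ccccc2)c(OCc2ccccc2)c1OCc1ccccc1)CC(=O)CC1=CC(=O)OC(C)(C)O1
A2 | alternative 1 | biaryl bis(2',4',6'-trihydroxychalcone) pentabenzyl ether | O=C(/C=C/c1cc(OCc2ccccc2)c(OCc2ccccc2)cc1-c1c(/C=C/C(=O)c2c(O)cc(O)cc2O)cc(OCc2ccccc2)c(OCc2ccccc2)c1OCc1ccccc1)c1c(O)cc(O)cc1O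
A3 | alternative 2 | biaryl bis[(Z)-2-(pinacolboryl)vinyl] pentabenzyl ether | CC1(C)OB(OC1(C)C)/C=C\c1cc(OCc2ccccc2)c(OCc2ccccc2)cc1-c1c(/C=C\B2OC(C)(C)C(C)(C)O2)cc(OCc2ccccc2)c(OCc2ccccc2)c1OCc1ccccc1
A4 | alternative 2 | 3,5-bis(benzyloxy)-2-(hydroxymethyl)phenol | OCc1c(O)cc(OCc2ccccc2)cc1OCc1ccccc1
A5 | alternative 2 | nonabenzyl bis(cis-3-pinacolboryl flavan) | C(c1ccccc1)Oc1cc(OCc2ccccc2)c2c(c1)O[C@H](c1cc(OCc3ccccc3)c(OCc3ccccc3)cc1-c1c([C@H]3Oc4cc(OCc5ccccc5)cc(OCc5ccccc5)c4C[C@H]3B3OC(C)(C)C(C)(C)O3)cc(OCc3ccccc3)c(OCc3ccccc3)c1OCc1ccccc1)[C@H](B1OC(C)(C)C(C)(C)O1)C2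
A6 | alternative 3 | biaryl bis[1-hydroxy-2-(tert-butyldimethylsilyloxy)-3-(2-bromo-4,6-bis(benzyloxy)phenyl)propyl] pentabenzyl ether | O[C@H](c1cc(OCc2ccccc2)c(OCc2ccccc2)cc1-c1c([C@H]([C@H](O[Si](C)(C)C(C)(C)C)Cc2c(Br)cc(OCc3ccccc3)cc2OCc2ccccc2)O)cc(OCc2ccccc2)c(OCc2ccccc2)c1OCc1ccccc1)[C@H](O[Si](C)(C)C(C)(C)C)Cc1c(Br)cc(OCc2ccccc2)cc1OCc1ccccc1
A7 | alternative 3 | nonabenzyl 3,3'-bis(tert-butyldimethylsilyl) degalloyl theasinensin F | C(c1ccccc1)Oc1cc(OCc2ccccc2)c2c(c1)O[C@H](c1cc(OCc3ccccc3)c(OCc3ccccc3)cc1-c1c([C@H]3Oc4cc(OCc5ccccc5)cc(OCc5ccccc5)c4C[C@H]3O[Si](C)(C)C(C)(C)C)cc(OCc3ccccc3)c(OCc3ccccc3)c1OCc1ccccc1)[C@H](O[Si](C)(C)C(C)(C)C)C2
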